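# Proposed total synthesis of CNP0105745.1

## Analysis of the target

Remark on numbering: the core is numbered as a 6,8-dioxabicyclo[3.2.2]nonan-7-one. C1 and C5 are the bridgeheads, C2–C3–C4 is the carbon bridge, O6–C7(=O) the lactone bridge and O8–C9 the ether bridge. Side chain A is the (3Z)-5-hydroxy-3-methylpent-3-en-1-yl group on C9 (C1″–C5″). Side chain B is the (3Z)-5-hydroxy-4-methylpent-3-en-1-yl group on C1 (C1′–C5′). The target is the (1R,2S,5R,9S) isomer.

The core is an oxepane (O8, C9, C5, C4, C3, C2, C1) bridged from C1 to C5 by the lactone unit C7(=O)–O6, so a 1,4-dioxan-2-one (C1, C7, O6, C5, C9, O8) and an ε-lactone share the two bridgeheads. There are four stereocentres. C1 and C5 are locked to each other by the bicycle. C9 carries side chain A trans to O6 across C9–C5, and the C2 hydroxyl is anti-periplanar to O8 across C1–C2, on the side of the lactone bridge. C1 is the hardest atom: it is fully substituted and bonded at once to ether oxygen O8, acyl carbon C7, carbinol carbon C2 and a chain with β-hydrogens. Both side chains end in (Z)-trisubstituted primary allylic alcohols, which are further stereo-elements. The sensitive groups are the β-hydroxy lactone (retro-aldol of C1–C2 under base), the bridged lactone (hydrides, strong nucleophiles) and the allylic alcohols (acid ionisation, Z/E drift). The synthesis is hard because O8 joins a tertiary and a hindered secondary carbon, an enolate at C1 would sit next to more acidic sites, and C1 and C2 must be set together.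

The feature that invites the chosen move is the triad O8–C1–C2. It is what remains when a carbon (C2) migrates from an oxonium oxygen (O8) to the adjacent ylide carbon (C1). Returning C2 to O8 contracts the oxepane to a six-membered lactol ring O8–C9–C5–C4–C3–C2, with its ring oxygen on C9, a carbonyl-derived carbinol at C5 and an acetal at C2. That is the substitution pattern of an Achmatowicz product.

## Retrosynthetic reasoning

**26 to 25.** Only the three silyl ethers are cut. Every skeletal bond and all four stereocentres are already present in 25. The forward step must remove silicon without base, because the β-hydroxy lactone can undergo retro-aldol cleavage.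

**25 to 22 (key disconnection).** Bonds C1–C2 and C1–O8 are cut and C2–O8 is restored, the retron of a [1,2]-Stevens shift in oxonium ylide 24. This gives diazo ester 22, whose only ring is an oxane. The cut is made here because one event then builds the quaternary C1, both C1 bonds that are hardest to make, and both rings of the bicycle, without ever forming an enolate. C1 is fixed by the bridgehead constraint and C2 is relayed from the acetal carbon. The forward reaction must capture the carbene at the oxane oxygen faster than hydride shift or C–H insertion, and must move the acetal carbon with retention.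

**22 to 19 and 6.** The ester bond C7–O6 and the bond C1–C1′ are cut. Acetoacetate 20 is the linchpin: acylation of tertiary alcohol 19, C-alkylation with iodide 6 to 21, then deacylative diazo transfer. The acetyl group serves as a traceless activator and places the diazo group on the carbon that already bears side chain B.

**19 to 17.** The C5–CH3 bond is cut and the C3–C4 unsaturation restored, via allylic alcohol 18. Addition of a methyl nucleophile to enone 17 is steered by the anomeric silyloxy group, so the future C2 controls C5 before it later becomes C2 itself.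

**17 to 15.** The pyranone ring of 16 is unravelled to furyl carbinol 15 (Achmatowicz rearrangement). The C9–O8 bond comes from the carbinol, and C5, C4, C3 and C2 come from the furan. This makes the six-membered lactol on the secondary oxygen by construction, not the five-membered one on the tertiary oxygen.

**15 to 10 and 11.** The C9–C5 bond is cut: addition of lithiated furan 11 (as 12) to aldehyde 10, oxidation to ketone 14 and catalytic asymmetric transfer hydrogenation. C9 is the only stereocentre set by an external chiral agent; all others are relayed from it.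

**10 to 7.** Nerol 7 supplies the (Z)-alkene of side chain A ready-made. Its distal prenyl alkene is excised by way of silyl ether 8 and epoxide 9.

**6 to 1 and 2.** The C3′=C4′ alkene of side chain B is cut in the Wittig sense. Phosphonium salt 1 (as ylide 3) and α-silyloxy ketone 2 give 4 with the oxygenated carbon cis to the chain. Alcohol 5 and iodide 6 follow by selective desilylation and iodination.

## Alternatives that were turned down

**Alternative 1:** (textbook) Disconnect the lactone C7–O6 and the ether O8–C9. Forward, the acyclic epoxy diol ester A1 would cyclise by attack of its tertiary C1 hydroxyl on C9 of the epoxide (7-endo) to the oxepane hydroxy ester A2, which would then lactonise from C5–OH onto C7. It was turned down for three reasons.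
- The attack must occur at the less substituted epoxide carbon in the endo mode. The same hydroxyl reaches tertiary C5 by 6-exo closure and the C2 hydroxyl reaches it by 5-exo closure; both are favoured by ring size and by cation stability at C5.
- Nothing at C9 can direct the nucleophile there.
- A1 itself needs two separate asymmetric oxidations on a tetraene, with site-selectivity and protecting-group problems, so each stereocentre is bought separately and the step count is high.

**Alternative 2:** Disconnect C1–C2 in the aldol sense. Forward, the lactone enolate of dioxanone aldehyde A3 would add to its tethered aldehyde (7-enolendo-exo-trig) to close the carbon bridge. It was turned down for three reasons.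
- The aldehyde α-hydrogens at C3 are several pK units more acidic than the tertiary α-alkoxy lactone hydrogen at C1, so base enolises the wrong site.
- Masking the aldehyde as an acetal and closing in the Mukaiyama manner gives a C2 ether, not the alcohol.
- A3 needs the O8–C1 ether made beforehand on a substrate whose free C9 hydroxyl and C2 aldehyde close to a lactol, so C2 must be carried at the alcohol level through extra protection and oxidation steps.

The chosen key step forms the same bond directly from that lactol, with both reactive partners generated together.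

**Alternative 3:** Medium ring first. Disconnect O8–C1 as an epoxide opening across a preformed seven-membered lactone. Forward, the unsaturated ε-lactone A4 (from ring-closing metathesis) would be epoxidised to A5, and the C9 hydroxyl would open the epoxide at C1 with inversion. The anti relationship of O8 and the C2 hydroxyl in the target fits this. It was turned down for three reasons.
- The attack is needed at the fully substituted α-carbon of a glycidic ester. The β-carbon C2 is equally reachable (also a six-membered ether ring and a bicyclo[3.2.2] frame) and electronically preferred, which leads to a constitutional isomer.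
- The face of epoxidation of the electron-poor enoate is not controlled by the remote C5 centre.
- The metathesis must form a trisubstituted enoate from a 1,1-disubstituted acrylate, after selective acylation of a tertiary hydroxyl in the presence of a secondary one.

Key step: step 17

## Steps

Step 1
Reactants: 1 [3-(tert-butyldimethylsilyloxy)propyl]triphenylphosphonium bromide; 2 1-(tert-butyldiphenylsilyloxy)propan-2-one
Product: 4 (Z)-1-(tert-butyldimethylsilyloxy)-5-(tert-butyldiphenylsilyloxy)-4-methylpent-3-ene, via phosphorus ylide 3 (not isolated)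
Conditions: KN(SiMe3)2, THF, −78 °C; then 2, −78 °C to rt
Reagents that add atoms: none
Why: Wittig olefination of a non-stabilised ylide with an α-oxygenated methyl ketone under salt-free conditions should give the trisubstituted alkene with the oxygenated CH2 cis to the chain, which is the C3′=C4′ geometry of side chain B.

Step 2
Reactants: 4 (Z)-1-(tert-butyldimethylsilyloxy)-5-(tert-butyldiphenylsilyloxy)-4-methylpent-3-ene
Product: 5 (Z)-5-(tert-butyldiphenylsilyloxy)-4-methylpent-3-en-1-ol
Conditions: PPTS (cat.), MeOH, rt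
Reagents that add atoms: none
Why: Acid-catalysed methanolysis cleaves a primary tert-butyldimethylsilyl ether much faster than a tert-butyldiphenylsilyl ether, so only the homoallylic hydroxyl should be freed.

Step 3
Reactants: 5 (Z)-5-(tert-butyldiphenylsilyloxy)-4-methylpent-3-en-1-ol
Product: 6 (Z)-tert-butyl[(5-iodo-2-methylpent-2-en-1-yl)oxy]diphenylsilane
Conditions: I2, PPh3, imidazole, CH2Cl2, 0 °C
Reagents that add atoms: iodine, II
Why: Appel-type iodination of a primary alcohol proceeds under neutral conditions that leave the allylic silyl ether and the alkene geometry untouched.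

Step 4
Reactants: 7 nerol, (2Z)-3,7-dimethylocta-2,6-dien-1-ol
Product: 8 neryl tert-butyldiphenylsilyl ether, (2Z)-1-(tert-butyldiphenylsilyloxy)-3,7-dimethylocta-2,6-diene
Conditions: TBDPSCl, imidazole, CH2Cl2, rt
Reagents that add atoms: tert-butyl(chloro)diphenylsilane, CC(C)(C)[Si](Cl)(c1ccccc1)c1ccccc1
Why: Standard silylation; the acid-stable silyl ether is chosen to survive the periodic acid cleavage and all later steps.

Step 5
Reactants: 8 neryl tert-butyldiphenylsilyl ether
Product: 9 racemic tert-butyl{[(2Z)-5-(3,3-dimethyloxiran-2-yl)-3-methylpent-2-en-1-yl]oxy}diphenylsilane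
Conditions: mCPBA, CH2Cl2, −20 °C to 0 °C
Reagents that add atoms: 3-chloroperbenzoic acid, OOC(=O)c1cccc(Cl)c1
Why: Peracid epoxidation should favour the remote, more electron-rich trisubstituted alkene because the 2,3-alkene is deactivated inductively by the allylic oxygen; the epoxide configuration is irrelevant since both carbons are cleaved next.

Step 6
Reactants: 9 racemic 6,7-epoxide of neryl tert-butyldiphenylsilyl ether
Product: 10 (4Z)-6-(tert-butyldiphenylsilyloxy)-4-methylhex-4-enal
Conditions: H5IO6, THF/H2O, 0 °C
Reagents that add atoms: none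
Why: Periodic acid opens the epoxide hydrolytically and cleaves the resulting glycol in the same flask, releasing acetone and the aldehyde that becomes C9.

Step 7
Reactants: 10 (4Z)-6-(tert-butyldiphenylsilyloxy)-4-methylhex-4-enal; 11 furan
Product: 13 racemic (4Z)-6-(tert-butyldiphenylsilyloxy)-1-(furan-2-yl)-4-methylhex-4-en-1-ol, via 2-furyllithium 12 (not isolated)
Conditions: 11, n-BuLi, THF, −78 °C to 0 °C; then 10, −78 °C
Reagents that add atoms: none
Why: α-Lithiation of furan and 1,2-addition to the aldehyde form the C9–C5 bond; the furan carries the future C5, C4, C3 and C2.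

Step 8
Reactants: 13 racemic (4Z)-6-(tert-butyldiphenylsilyloxy)-1-(furan-2-yl)-4-methylhex-4-en-1-ol
Product: 14 (4Z)-6-(tert-butyldiphenylsilyloxy)-1-(furan-2-yl)-4-methylhex-4-en-1-one
Conditions: Dess–Martin periodinane, CH2Cl2, rt
Reagents that add atoms: none
Why: Mild oxidation of the furyl carbinol to the 2-acylfuran, which tolerates the furan ring, the alkene and the silyl ether.

Step 9
Reactants: 14 (4Z)-6-(tert-butyldiphenylsilyloxy)-1-(furan-2-yl)-4-methylhex-4-en-1-one
Product: 15 (1S,4Z)-6-(tert-butyldiphenylsilyloxy)-1-(furan-2-yl)-4-methylhex-4-en-1-ol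
Conditions: RuCl(p-cymene)[(S,S)-TsDPEN] (1 mol %), HCO2H/Et3N (5:2), rt
Reagents that add atoms: none
Why: Noyori asymmetric transfer hydrogenation of a heteroaryl alkyl ketone; the (S,S)-catalyst delivers hydride to the face that gives the (S)-carbinol when the furyl group is the π-substituent, which sets C9 (the future 9S centre) and is the only stereocentre set by an external chiral agent.

Step 10
Reactants: 15 (1S,4Z)-6-(tert-butyldiphenylsilyloxy)-1-(furan-2-yl)-4-methylhex-4-en-1-ol
Product: 16 (2S)-2-[(3Z)-5-(tert-butyldiphenylsilyloxy)-3-methylpent-3-en-1-yl]-6-hydroxy-2H-pyran-3(6H)-one (anomeric mixture)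
Conditions: VO(acac)2 (5 mol %), t-BuOOH, CH2Cl2, 0 °C to rt
Reagents that add atoms: tert-butyl hydroperoxide, CC(C)(C)OO
Why: Achmatowicz rearrangement by hydroxyl-directed oxidation of the furan; the carbinol oxygen becomes ring oxygen O8 on C9, the furan C2 becomes the C5 ketone and the furan C5 becomes the lactol carbon (future C2), while the remote alkene has no allylic hydroxyl to direct the vanadium peroxide.

Step 11
Reactants: 16 (2S)-2-[(3Z)-5-(tert-butyldiphenylsilyloxy)-3-methylpent-3-en-1-yl]-6-hydroxy-2H-pyran-3(6H)-one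
Product: 17 (2S,6S)-6-(tert-butyldimethylsilyloxy)-2-[(3Z)-5-(tert-butyldiphenylsilyloxy)-3-methylpent-3-en-1-yl]-2H-pyran-3(6H)-one (2,6-trans)
Conditions: TBSCl, imidazole, CH2Cl2, 0 °C
Reagents that add atoms: tert-butyl(chloro)dimethylsilane, CC(C)(C)[Si](C)(C)Cl
Why: Silylation of the lactol should give mainly the 2,6-trans silyl acetal (anomeric effect places the silyloxy group pseudo-axial, opposite the pseudo-equatorial side chain); the minor cis anomer is removed by chromatography.

Step 12
Reactants: 17 (2S,6S)-6-(tert-butyldimethylsilyloxy)-2-[(3Z)-5-(tert-butyldiphenylsilyloxy)-3-methylpent-3-en-1-yl]-2H-pyran-3(6H)-one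
Product: 18 (2S,3R,6S)-6-(tert-butyldimethylsilyloxy)-2-[(3Z)-5-(tert-butyldiphenylsilyloxy)-3-methylpent-3-en-1-yl]-3-methyl-3,6-dihydro-2H-pyran-3-ol
Conditions: MeLi, CeCl3, THF, −78 °C
Reagents that add atoms: methyllithium, [Li]C
Why: 1,2-Addition of the organocerium reagent to the enone should occur anti to the pseudo-axial anomeric silyloxy group, as nucleophiles do with 6-alkoxy-2H-pyran-3(6H)-ones, which puts the methyl cis to side chain A and the new hydroxyl trans to it (future 5R).

Step 13
Reactants: 18 (2S,3R,6S)-6-(tert-butyldimethylsilyloxy)-2-[(3Z)-5-(tert-butyldiphenylsilyloxy)-3-methylpent-3-en-1-yl]-3-methyl-3,6-dihydro-2H-pyran-3-ol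
Product: 19 (2S,3R,6S)-6-(tert-butyldimethylsilyloxy)-2-[(3Z)-5-(tert-butyldiphenylsilyloxy)-3-methylpent-3-en-1-yl]-3-methyloxan-3-ol
Conditions: H2 (1 atm), RhCl(PPh3)3 (10 mol %), benzene, rt
Reagents that add atoms: none
Why: Homogeneous hydrogenation with RhCl(PPh3)3 reduces cis-disubstituted alkenes and leaves trisubstituted ones, so only the ring alkene should be saturated, without hydrogenolysis of the allylic acetal; no stereocentre is created.

Step 14
Reactants: 19 (2S,3R,6S)-6-(tert-butyldimethylsilyloxy)-2-[(3Z)-5-(tert-butyldiphenylsilyloxy)-3-methylpent-3-en-1-yl]-3-methyloxan-3-ol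
Product: 20 (2S,3R,6S)-6-(tert-butyldimethylsilyloxy)-2-[(3Z)-5-(tert-butyldiphenylsilyloxy)-3-methylpent-3-en-1-yl]-3-methyloxan-3-yl 3-oxobutanoate
Conditions: 2,2,6-trimethyl-4H-1,3-dioxin-4-one, xylenes, 130 °C
Reagents that add atoms: 2,2,6-trimethyl-4H-1,3-dioxin-4-one, CC1=CC(=O)OC(C)(C)O1
Why: Thermal retro-[4+2] of the dioxinone releases acetylketene, which acylates even hindered tertiary alcohols under neutral conditions; this forms the future C7–O6 ester bond.

Step 15
Reactants: 20 oxan-3-yl 3-oxobutanoate (acetoacetate of 19); 6 (Z)-tert-butyl[(5-iodo-2-methylpent-2-en-1-yl)oxy]diphenylsilane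
Product: 21 (2S,3R,6S)-6-(tert-butyldimethylsilyloxy)-2-[(3Z)-5-(tert-butyldiphenylsilyloxy)-3-methylpent-3-en-1-yl]-3-methyloxan-3-yl (5Z)-2-acetyl-7-(tert-butyldiphenylsilyloxy)-6-methylhept-5-enoate (both epimers at the acetyl-bearing carbon)
Conditions: NaH, THF/DMF, 0 °C; then 6, rt to 40 °C
Reagents that add atoms: none
Why: C-Alkylation of the β-keto ester enolate with the primary iodide attaches side chain B to the future C1; the new centre is destroyed in the next step, so its configuration does not matter.

Step 16
Reactants: 21 α-alkylated acetoacetate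
Product: 22 (2S,3R,6S)-6-(tert-butyldimethylsilyloxy)-2-[(3Z)-5-(tert-butyldiphenylsilyloxy)-3-methylpent-3-en-1-yl]-3-methyloxan-3-yl (5Z)-7-(tert-butyldiphenylsilyloxy)-2-diazo-6-methylhept-5-enoate
Conditions: 4-acetamidobenzenesulfonyl azide, DBU, MeCN, 0 °C to rt
Reagents that add atoms: 4-acetamidobenzenesulfonyl azide, CC(=O)Nc1ccc(cc1)S(=O)(=O)N=[N+]=[N-]
Why: Regitz deacylative diazo transfer: the α-monosubstituted β-keto ester takes up the diazo group and loses the acetyl group to the sulfonamide, giving the α-alkyl α-diazo ester under mild basic conditions.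

Step 17
Reactants: 22 oxan-3-yl α-alkyl α-diazo ester
Product: 25 (1R,2S,5R,9S)-2-(tert-butyldimethylsilyloxy)-1-[(3Z)-5-(tert-butyldiphenylsilyloxy)-4-methylpent-3-en-1-yl]-9-[(3Z)-5-(tert-butyldiphenylsilyloxy)-3-methylpent-3-en-1-yl]-5-methyl-6,8-dioxabicyclo[3.2.2]nonan-7-one, via rhodium carbene 23 (not isolated), via oxonium ylide 24 (not isolated)
Conditions: Rh2(O2CCPh3)4 (2 mol %), CH2Cl2, −78 °C to 0 °C, slow addition of 22
Reagents that add atoms: none
Why: The dirhodium catalyst should decompose 22 to carbene 23, whose carbon (future C1) is captured by the axial lone pair of the oxane oxygen (future O8) through a six-membered transition state, closing the 1,4-dioxan-2-one ring C1–C7–O6–C5–C9–O8 and giving the bridged bicyclo[3.3.1] oxonium ylide 24 with the oxonium oxygen at a bridgehead. A [1,2]-Stevens shift then moves the acetal carbon (future C2), the only group on oxygen that is stabilised as a radical or cation by its silyloxy substituent, from O8 to C1, which expands the oxane by one carbon to the oxepane, forms the C1–C2 bond and leaves the ester tether as the lactone bridge. The closest known reaction type is the dirhodium-catalysed oxonium ylide formation and [1,2]-shift of diazo esters and diazo ketones tethered to cyclic acetals, which gives ring-expanded oxygen-bridged lactones and ketones. C1 needs no external control, because the bridgeheads of the bicyclo[3.2.2] frame are locked and the 5R centre dictates 1R. C2 is set by the retention typical of the Stevens shift (recombination of a short-lived caged pair), which transfers the 6S acetal configuration of 22 into 2S; this epimer is also the less hindered one, since its silyloxy group points to the lactone bridge and away from side chain A. The step needs ylide formation to beat 1,2-hydride shift from C1′ and 1,5 C–H insertion at C9–H; the bulky, electron-rich triphenylacetate ligands and the low temperature disfavour hydride shift, and an ether lone pair is a better partner for the carbene than a hindered tertiary C–H bond. Cyclopropanation is not expected, because the alkene of side chain B could only give a bicyclo[2.1.0] ring and that of side chain A only a medium ring.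

Step 18
Reactants: 25 tris-silyl ether of the target
Product: 26 (1R,2S,5R,9S)-2-hydroxy-1-[(3Z)-5-hydroxy-4-methylpent-3-en-1-yl]-9-[(3Z)-5-hydroxy-3-methylpent-3-en-1-yl]-5-methyl-6,8-dioxabicyclo[3.2.2]nonan-7-one (CNP0105745.1)
Conditions: HF·pyridine, pyridine, THF, 0 °C to rt
Reagents that add atoms: none
Why: Buffered fluoride desilylation removes the secondary tert-butyldimethylsilyl and both primary tert-butyldiphenylsilyl ethers without base, so the β-hydroxy lactone should not undergo retro-aldol cleavage and the (Z)-allylic alcohols should not ionise.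

## Compound list

1 | [3-(tert-butyldimethylsilyloxy)propyl]triphenylphosphonium bromide | CC(C)(C)[Si](C)(C)OCCC[P+](c1ccccc1)(c1ccccc1)c1ccccc1.[Br-] | starting material
2 | 1-(tert-butyldiphenylsilyloxy)propan-2-one | CC(=O)CO[Si](c1ccccc1)(c1ccccc1)C(C)(C)C | starting material
3 | [3-(tert-butyldimethylsilyloxy)propylidene]triphenylphosphorane | CC(C)(C)[Si](C)(C)OCCC=P(c1ccccc1)(c1ccccc1)c1ccccc1 | intermediate (not isolated)
4 | (Z)-1-(tert-butyldimethylsilyloxy)-5-(tert-butyldiphenylsilyloxy)-4-methylpent-3-ene | CC(C)(C)[Si](C)(C)OCC/C=C(/C)CO[Si](c1ccccc1)(c1ccccc1)C(C)(C)C | intermediate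
5 | (Z)-5-(tert-butyldiphenylsilyloxy)-4-methylpent-3-en-1-ol | OCC/C=C(/C)CO[Si](c1ccccc1)(c1ccccc1)C(C)(C)C | intermediate
6 | (Z)-tert-butyl[(5-iodo-2-methylpent-2-en-1-yl)oxy]diphenylsilane | ICC/C=C(/C)CO[Si](c1ccccc1)(c1ccccc1)C(C)(C)C | intermediate
7 | nerol, (2Z)-3,7-dimethylocta-2,6-dien-1-ol | CC(C)=CCC/C(C)=C\CO | starting material
8 | (2Z)-1-(tert-butyldiphenylsilyloxy)-3,7-dimethylocta-2,6-diene | CC(C)=CCC/C(C)=C\CO[Si](c1ccccc1)(c1ccccc1)C(C)(C)C | intermediate
9 | racemic tert-butyl{[(2Z)-5-(3,3-dimethyloxiran-2-yl)-3-methylpent-2-en-1-yl]oxy}diphenylsilane | CC1(C)OC1CC/C(C)=C\CO[Si](c1ccccc1)(c1ccccc1)C(C)(C)C | intermediate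
10 | (4Z)-6-(tert-butyldiphenylsilyloxy)-4-methylhex-4-enal | O=CCC/C(C)=C\CO[Si](c1ccccc1)(c1ccccc1)C(C)(C)C | intermediate
11 | furan | c1ccoc1 | starting material
12 | 2-furyllithium | [Li]c1ccco1 | intermediate (not isolated)
13 | racemic (4Z)-6-(tert-butyldiphenylsilyloxy)-1-(furan-2-yl)-4-methylhex-4-en-1-ol | OC(CC/C(C)=C\CO[Si](c1ccccc1)(c1ccccc1)C(C)(C)C)c1ccco1 | intermediate
14 | (4Z)-6-(tert-butyldiphenylsilyloxy)-1-(furan-2-yl)-4-methylhex-4-en-1-one | O=C(CC/C(C)=C\CO[Si](c1ccccc1)(c1ccccc1)C(C)(C)C)c1ccco1 | intermediate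
15 | (1S,4Z)-6-(tert-butyldiphenylsilyloxy)-1-(furan-2-yl)-4-methylhex-4-en-1-ol | O[C@@H](CC/C(C)=C\CO[Si](c1ccccc1)(c1ccccc1)C(C)(C)C)c1ccco1 | intermediate
16 | (2S)-2-[(3Z)-5-(tert-butyldiphenylsilyloxy)-3-methylpent-3-en-1-yl]-6-hydroxy-2H-pyran-3(6H)-one (anomeric mixture) | O1[C@@H](CC/C(C)=C\CO[Si](c2ccccc2)(c2ccccc2)C(C)(C)C)C(=O)C=CC1O | intermediate
17 | (2S,6S)-6-(tert-butyldimethylsilyloxy)-2-[(3Z)-5-(tert-butyldiphenylsilyloxy)-3-methylpent-3-en-1-yl]-2H-pyran-3(6H)-one | O1[C@@H](CC/C(C)=C\CO[Si](c2ccccc2)(c2ccccc2)C(C)(C)C)C(=O)C=C[C@@H]1O[Si](C)(C)C(C)(C)C | intermediate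
18 | (2S,3R,6S)-6-(tert-butyldimethylsilyloxy)-2-[(3Z)-5-(tert-butyldiphenylsilyloxy)-3-methylpent-3-en-1-yl]-3-methyl-3,6-dihydro-2H-pyran-3-ol | O1[C@@H](CC/C(C)=C\CO[Si](c2ccccc2)(c2ccccc2)C(C)(C)C)[C@@](C)(C=C[C@@H]1O[Si](C)(C)C(C)(C)C)O | intermediate
19 | (2S,3R,6S)-6-(tert-butyldimethylsilyloxy)-2-[(3Z)-5-(tert-butyldiphenylsilyloxy)-3-methylpent-3-en-1-yl]-3-methyloxan-3-ol | O1[C@@H](CC/C(C)=C\CO[Si](c2ccccc2)(c2ccccc2)C(C)(C)C)[C@@](C)(CC[C@@H]1O[Si](C)(C)C(C)(C)C)O | intermediate
20 | (2S,3R,6S)-6-(tert-butyldimethylsilyloxy)-2-[(3Z)-5-(tert-butyldiphenylsilyloxy)-3-methylpent-3-en-1-yl]-3-methyloxan-3-yl 3-oxobutanoate | O1[C@@H](CC/C(C)=C\CO[Si](c2ccccc2)(c2ccccc2)C(C)(C)C)[C@@](C)(CC[C@@H]1O[Si](C)(C)C(C)(C)C)OC(=O)CC(C)=O | intermediate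
21 | (2S,3R,6S)-6-(tert-butyldimethylsilyloxy)-2-[(3Z)-5-(tert-butyldiphenylsilyloxy)-3-methylpent-3-en-1-yl]-3-methyloxan-3-yl (5Z)-2-acetyl-7-(tert-butyldiphenylsilyloxy)-6-methylhept-5-enoate (epimers at the acetyl-bearing carbon) | O1[C@@H](CC/C(C)=C\CO[Si](c2ccccc2)(c2ccccc2)C(C)(C)C)[C@@](C)(CC[C@@H]1O[Si](C)(C)C(C)(C)C)OC(=O)C(CC/C=C(/C)CO[Si](c1ccccc1)(c1ccccc1)C(C)(C)C)C(C)=O | intermediate
22 | (2S,3R,6S)-6-(tert-butyldimethylsilyloxy)-2-[(3Z)-5-(tert-butyldiphenylsilyloxy)-3-methylpent-3-en-1-yl]-3-methyloxan-3-yl (5Z)-7-(tert-butyldiphenylsilyloxy)-2-diazo-6-methylhept-5-enoate | O1[C@@H](CC/C(C)=C\CO[Si](c2ccccc2)(c2ccccc2)C(C)(C)C)[C@@](C)(CC[C@@H]1O[Si](C)(C)C(C)(C)C)OC(=O)C(=[N+]=[N-])CC/C=C(/C)CO[Si](c1ccccc1)(c1ccccc1)C(C)(C)C | intermediate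
23 | rhodium carbene formed from 22 by loss of the diazo nitrogens (the Rh2(O2CCPh3)4 core is abbreviated to one Rh atom in the SMILES) | O1[C@@H](CC/C(C)=C\CO[Si](c2ccccc2)(c2ccccc2)C(C)(C)C)[C@@](C)(CC[C@@H]1O[Si](C)(C)C(C)(C)C)OC(=O)C(=[Rh])CC/C=C(/C)CO[Si](c1ccccc1)(c1ccccc1)C(C)(C)C | intermediate (not isolated)
24 | bridged bicyclo[3.3.1] oxonium ylide (oxane oxygen bonded to the former carbene carbon; carbanion α to the ester carbonyl) | C/C(=C/CC[C-]1[O+]2[C@@H](CC/C(C)=C\CO[Si](c3ccccc3)(c3ccccc3)C(C)(C)C)[C@@](C)(CC[C@@H]2O[Si](C)(C)C(C)(C)C)OC1=O)CO[Si](c1ccccc1)(c1ccccc1)C(C)(C)C | intermediate (not isolated)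
25 | (1R,2S,5R,9S)-2-(tert-butyldimethylsilyloxy)-1-[(3Z)-5-(tert-butyldiphenylsilyloxy)-4-methylpent-3-en-1-yl]-9-[(3Z)-5-(tert-butyldiphenylsilyloxy)-3-methylpent-3-en-1-yl]-5-methyl-6,8-dioxabicyclo[3.2.2]nonan-7-one | C/C(=C/CC[C@@]12O[C@@H](CC/C(C)=C\CO[Si](c3ccccc3)(c3ccccc3)C(C)(C)C)[C@@](C)(CC[C@@H]1O[Si](C)(C)C(C)(C)C)OC2=O)CO[Si](c1ccccc1)(c1ccccc1)C(C)(C)C | intermediate
26 | (1R,2S,5R,9S)-2-hydroxy-1-[(3Z)-5-hydroxy-4-methylpent-3-en-1-yl]-9-[(3Z)-5-hydroxy-3-methylpent-3-en-1-yl]-5-methyl-6,8-dioxabicyclo[3.2.2]nonan-7-one | C/C(=C/CC[C@@]12O[C@@H](CC/C(C)=C\CO)[C@@](C)(CC[C@@H]1O)OC2=O)CO | target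

## Step count and least certain steps

Total step count: 18. Longest linear sequence: 15 steps (steps 4 to 18, from nerol 7); steps 1 to 3 prepare iodide 6.

**Step 17 (key step).** Carbene 23 may be lost before it reaches the oxane oxygen, by 1,2-hydride migration from C1′ (giving an enoate) or by 1,5 C–H insertion into the activated C9–H bond. Both are unimolecular and compete with a ylide formation that needs the less populated chair with the acyloxy group axial. After ylide formation, the migrating pair may relax before recombination, which would erode the configuration at C2. Elimination within the ylide is a further leak.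

The fallback sets out from 20 and returns at 25. It replaces the α-alkyl carbene by a vinyl carbene that has no hydrogen able to shift, and attaches side chain B after the skeletal event.
- Diazo transfer to 20 without deacylation (4-acetamidobenzenesulfonyl azide, Et3N) should give the diazoacetoacetate F1.
- NaBH4 reduces its ketone to the hydroxy diazo ester F2, and POCl3/Et3N dehydrates this to the vinyl diazoacetate F3.
- Rh2(OAc)4 then effects the same ylide formation and [1,2]-shift to the 1-ethenyl bicycle F4.
- 9-BBN hydroborates the vinyl group selectively to the borane F5.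
- F5 is coupled in the same flask (Pd(dppf)Cl2, AsPh3, Cs2CO3, DMF/H2O; B-alkyl Suzuki–Miyaura coupling, retention of alkene geometry) with the (Z)-vinyl iodide F7, obtained by silylation of the known (Z)-3-iodo-2-methylprop-2-en-1-ol F6. This delivers 25.

**Step 12.** The facial selectivity of the methyl addition may be poor if the anomeric silyloxy group shields its face less than expected, or if the side chain at C2 of the pyranone deflects the reagent; this would give the C5 epimer. Enolisation or conjugate addition may also compete.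

The fallback sets out from 17 and returns at 19, and also removes the selective hydrogenation of step 13.
- Conjugate reduction of 17 with [(Ph3P)CuH]6 gives the saturated ketone F8.
- Dimethylsulfonium methylide (from Me3S+ I− and KN(SiMe3)2) transfers methylene by axial attack, anti to the axial anomeric silyloxy group, to give the spiro-epoxide F9 with its oxygen equatorial and trans to the side chain.
- LiEt3BH opens the epoxide at the CH2 terminus to give 19.

**Step 15.** C-Alkylation with a homoallylic iodide may be slow, and E2 elimination of the iodide to a diene, O-alkylation or double alkylation may consume an advanced intermediate.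

The fallback sets out from 6 and 19 and returns at 21. The alkylation is moved to cheap material and the fragments are joined by acylation.
- tert-Butyl acetoacetate (in excess) is alkylated with 6 (NaH, THF/DMF) to give F10.
- F10 is heated with 19 in xylenes at 140 °C, where loss of tert-butanol gives the α-alkyl acylketene, which acylates the tertiary alcohol to give 21.

**Step 10.** The vanadium peroxide may also be directed by the carbinol to the bishomoallylic alkene of side chain A (epoxidation followed by cyclisation to an oxolane) before the furan is consumed, and the lactol may be over-oxidised.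

The fallback sets out from 15 and returns at 16. It uses the furan as a diene instead of a directed oxygen transfer.
- Photo-oxygenation (O2, rose bengal, visible light, MeOH, −78 °C) adds singlet oxygen across the furan much faster than it undergoes an ene reaction with the trisubstituted alkene, giving the endoperoxide F11.
- Reduction with Me2S opens F11 to the ene-dione, which closes to lactol 16.

## Further compounds

F1 | step 17 | (2S,3R,6S)-6-(tert-butyldimethylsilyloxy)-2-[(3Z)-5-(tert-butyldiphenylsilyloxy)-3-methylpent-3-en-1-yl]-3-methyloxan-3-yl 2-diazo-3-oxobutanoate | O1[C@@H](CC/C(C)=C\CO[Si](c2ccccc2)(c2ccccc2)C(C)(C)C)[C@@](C)(CC[C@@H]1O[Si](C)(C)C(C)(C)C)OC(=O)C(=[N+]=[N-])C(C)=O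
F2 | step 17 | (2S,3R,6S)-6-(tert-butyldimethylsilyloxy)-2-[(3Z)-5-(tert-butyldiphenylsilyloxy)-3-methylpent-3-en-1-yl]-3-methyloxan-3-yl 2-diazo-3-hydroxybutanoate (carbinol epimers) | O1[C@@H](CC/C(C)=C\CO[Si](c2ccccc2)(c2ccccc2)C(C)(C)C)[C@@](C)(CC[C@@H]1O[Si](C)(C)C(C)(C)C)OC(=O)C(=[N+]=[N-])C(C)O
F3 | step 17 | (2S,3R,6S)-6-(tert-butyldimethylsilyloxy)-2-[(3Z)-5-(tert-butyldiphenylsilyloxy)-3-methylpent-3-en-1-yl]-3-methyloxan-3-yl 2-diazobut-3-enoate | O1[C@@H](CC/C(C)=C\CO[Si](c2ccccc2)(c2ccccc2)C(C)(C)C)[C@@](C)(CC[C@@H]1O[Si](C)(C)C(C)(C)C)OC(=O)C(=[N+]=[N-])C=C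
F4 | step 17 | (1R,2S,5R,9S)-2-(tert-butyldimethylsilyloxy)-9-[(3Z)-5-(tert-butyldiphenylsilyloxy)-3-methylpent-3-en-1-yl]-1-ethenyl-5-methyl-6,8-dioxabicyclo[3.2.2]nonan-7-one | C=C[C@@]12O[C@@H](CC/C(C)=C\CO[Si](c3ccccc3)(c3ccccc3)C(C)(C)C)[C@@](C)(CC[C@@H]1O[Si](C)(C)C(C)(C)C)OC2=O
F5 | step 17 | 9-borabicyclo[3.3.1]nonane adduct of F4 (boron on the terminal carbon of the former vinyl group) | C(C[C@@]12O[C@@H](CC/C(C)=C\CO[Si](c3ccccc3)(c3ccccc3)C(C)(C)C)[C@@](C)(CC[C@@H]1O[Si](C)(C)C(C)(C)C)OC2=O)B1C2CCCC1CCC2
F6 | step 17 | (Z)-3-iodo-2-methylprop-2-en-1-ol | I/C=C(/C)CO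
F7 | step 17 | (Z)-tert-butyl[(3-iodo-2-methylprop-2-en-1-yl)oxy]diphenylsilane | I/C=C(/C)CO[Si](c1ccccc1)(c1ccccc1)C(C)(C)C
F8 | step 12 | (2S,6S)-6-(tert-butyldimethylsilyloxy)-2-[(3Z)-5-(tert-butyldiphenylsilyloxy)-3-methylpent-3-en-1-yl]oxan-3-one | O1[C@@H](CC/C(C)=C\CO[Si](c2ccccc2)(c2ccccc2)C(C)(C)C)C(=O)CC[C@@H]1O[Si](C)(C)C(C)(C)C
F9 | step 12 | spiro-epoxide of F8: 6-(tert-butyldimethylsilyloxy)-4-[(3Z)-5-(tert-butyldiphenylsilyloxy)-3-methylpent-3-en-1-yl]-1,5-dioxaspiro[2.5]octane, epoxide oxygen trans to the side chain | O1[C@@H](CC/C(C)=C\CO[Si](c3ccccc3)(c3ccccc3)C(C)(C)C)[C@@]2(CO2)CC[C@@H]1O[Si](C)(C)C(C)(C)C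
F10 | step 15 | racemic tert-butyl (5Z)-2-acetyl-7-(tert-butyldiphenylsilyloxy)-6-methylhept-5-enoate | CC(=O)C(CC/C=C(/C)CO[Si](c1ccccc1)(c1ccccc1)C(C)(C)C)C(=O)OC(C)(C)C
F11 | step 10 | furan endoperoxide of 15 (2,3,7-trioxabicyclo[2.2.1]hept-5-ene carrying the (S)-carbinol side chain at a bridgehead) | O[C@@H](CC/C(C)=C\CO[Si](c1ccccc1)(c1ccccc1)C(C)(C)C)C12OOC(C=C1)O2
A1 | alternative 1 | acyclic epoxy diol ester, methyl 2,3-dihydroxy ester with the C9/C5 epoxide of an (E)-alkene (shown without protecting groups) | C/C(=C/CC[C@](O)(C(=O)OC)[C@@H](O)CC[C@@]1(C)O[C@@H]1CC/C(C)=C\CO)CO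
A2 | alternative 1 | oxepane hydroxy ester, methyl (2R,3S,6R,7S)-3,6-dihydroxy-2-[(3Z)-5-hydroxy-4-methylpent-3-en-1-yl]-7-[(3Z)-5-hydroxy-3-methylpent-3-en-1-yl]-6-methyloxepane-2-carboxylate | C/C(=C/CC[C@@]1(C(=O)OC)O[C@@H](CC/C(C)=C\CO)[C@](C)(O)CC[C@@H]1O)CO
A3 | alternative 2 | (5S,6R)-3-[(3Z)-5-hydroxy-4-methylpent-3-en-1-yl]-5-[(3Z)-5-hydroxy-3-methylpent-3-en-1-yl]-6-methyl-6-(3-oxopropyl)-1,4-dioxan-2-one (epimers at C3) | C/C(=C/CCC1O[C@@H](CC/C(C)=C\CO)[C@@](C)(CCC=O)OC1=O)CO
A4 | alternative 3 | (7R)-7-[(1S,4Z)-1,6-dihydroxy-4-methylhex-4-en-1-yl]-3-[(3Z)-5-hydroxy-4-methylpent-3-en-1-yl]-7-methyl-6,7-dihydrooxepin-2(5H)-one | C/C(=C/CCC1=CCC[C@](C)([C@@H](O)CC/C(C)=C\CO)OC1=O)CO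
A5 | alternative 3 | 3,4-epoxide of A4 (epoxide oxygen on the face opposite to the one O8 must enter) | C/C(=C/CC[C@]12O[C@H]1CC[C@](C)([C@@H](O)CC/C(C)=C\CO)OC2=O)CO
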